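Numbering N1, O2, C3, C3a, C4–C6, C6a, the target is (3S,3aS,6aR) with H3, H3a and H6a on one face. Both pyridin-3-yl ends are cut last (two C(sp3)–C(sp2) bonds) to a bis(terminal alkene) and two molecules of 3-bromopyridine.
C3–H is traced to a C3 hemiketal (hydride to the oxocarbenium ion from the convex face), and the C3–octenyl bond to a Grignard addition at a C3 lactone carbonyl.
The strategy rests on the array N1–C6a–C3a–C3–O2 of the isoxazolidine ring fused to the cyclopentane: with C3 as a carbonyl carbon it is the lactone of a cis β-(hydroxyamino) acid. It is cut at N1–C6a (aza-Michael) and O2–C3 (O-acylation) into a cyclopent-1-enyl acyl pyrazole and N-(dodec-11-enyl)hydroxylamine.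
Ring order: the cyclopentane is bought as cyclopent-1-ene-1-carboxylic acid, the isoxazolidine is the only ring made (key step, which also sets C6a and C3a), and both pyridine rings are bought.
The two partners come from the acid chloride plus 3,5-dimethylpyrazole, and from 12-bromododec-1-ene plus N,O-bis-Boc-hydroxylamine.

Key step: step 4

Assumption: the sense of induction of the Mg(II)–bis(oxazoline) catalyst on this cyclic acceptor is not fixed in advance; both antipodes of 2,2′-(cyclopropane-1,1-diyl)bis(3a,8a-dihydro-8H-indeno[1,2-d]oxazole) are commercial, and L* in step 4 means the antipode that sends nitrogen to the Re face of C2 of the cyclopentene (giving 6aR).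

Step 1
Reactants: 1 cyclopent-1-ene-1-carboxylic acid
Product: 3 1-(cyclopent-1-en-1-ylcarbonyl)-3,5-dimethyl-1H-pyrazole, via cyclopent-1-ene-1-carbonyl chloride 2 (not isolated)
Conditions: (COCl)2, DMF (cat.), CH2Cl2, 0 °C → rt; concentrate; then 3,5-dimethylpyrazole, Et3N, CH2Cl2, 0 °C → rt
Reagents that add atoms: 3,5-dimethyl-1H-pyrazole, Cc1cc(C)[nH]n1
Why: Acid chloride formation through the Vilsmeier-type chloroiminium species followed by N-acylation of the symmetric pyrazole is routine acyl substitution; no stereocentre is involved.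

Step 2
Reactants: 4 12-bromododec-1-ene; 5 tert-butyl N-[(tert-butoxycarbonyl)oxy]carbamate (N,O-bis-Boc-hydroxylamine)
Product: 6 tert-butyl N-[(tert-butoxycarbonyl)oxy]-N-(dodec-11-en-1-yl)carbamate
Conditions: K2CO3, DMF, rt → 40 °C
Reagents that add atoms: none
Why: SN2 alkylation of the acidic N–H of the doubly acylated hydroxylamine by a primary bromide; oxygen is blocked as the carbonate, so only the N-monoalkyl product can form.

Step 3
Reactants: 6 tert-butyl N-[(tert-butoxycarbonyl)oxy]-N-(dodec-11-en-1-yl)carbamate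
Product: 7 N-(dodec-11-en-1-yl)hydroxylamine
Conditions: TFA, CH2Cl2, 0 °C → rt; then aq NaHCO3, degassed Et2O; used at once under Ar
Reagents that add atoms: none
Why: Acidolysis removes the carbamate and the carbonate Boc groups (tert-butyl cation loss, then decarboxylation); a monosubstituted alkene should not add TFA in this short, cold treatment, and the free base is liberated so that no acid competes for the Mg(II) catalyst.

Step 4
Reactants: 3 1-(cyclopent-1-en-1-ylcarbonyl)-3,5-dimethyl-1H-pyrazole; 7 N-(dodec-11-en-1-yl)hydroxylamine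
Product: 9 (3aS,6aR)-1-(dodec-11-en-1-yl)hexahydro-3H-cyclopenta[c]isoxazol-3-one, via aza-Michael adduct 8 (not isolated)
Conditions: Mg(NTf2)2 (10 mol%), L* (11 mol%), 4 Å MS, CH2Cl2, −40 °C, slow addition of 7; then Et3N (0.3 equiv), −40 °C → rt
Reagents that add atoms: none
Why: The Mg(II)–bis(oxazoline) complex binds 3 through the carbonyl oxygen and pyrazole N2, the α-effect nitrogen of 7 adds to C2 of the cyclopentene (the future C6a) on its Re face to give adduct 8 after proton transfer to C3a, and the N–OH oxygen then attacks the Mg-activated acyl carbon and expels 3,5-dimethylpyrazole. The closest known reaction type is the Mg(II)/bis(oxazoline)-catalysed conjugate addition–cyclisation of N-benzylhydroxylamine with enoyl 3,5-dimethylpyrazoles and with α,β-disubstituted enoyl imides, which gives isoxazolidin-5-ones directly. The isoxazolidinone ring closes by 5-exo-trig acyl substitution (oxygen on C3), so N1–C6a and O2–C3 are both formed in one flask. C6a is set by the ligand, which shields one face of the chelated acceptor; C3a is set by the ring, because it is epimerisable through the Mg enolate of the acyl pyrazole (helped by Et3N) and only the cis (1S,2R) epimer of 8 can lactonise, a trans-fused bicyclo[3.3.0] lactone being strongly disfavoured, so any trans adduct from syn N/H delivery should drain through the cis one. The step needs attack of nitrogen at the β-carbon instead of N- or O-acylation at the carbonyl, and the bidentate chelation that activates the β-position together with the hindered α-branched carbonyl should secure it; the remote terminal alkene is inert.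

Step 5
Reactants: 9 (3aS,6aR)-1-(dodec-11-en-1-yl)hexahydro-3H-cyclopenta[c]isoxazol-3-one; 10 8-bromooct-1-ene
Product: 12 (3aS,6aR)-1-(dodec-11-en-1-yl)-3-(oct-7-en-1-yl)hexahydro-1H-cyclopenta[c]isoxazol-3-ol (C3 anomers), via oct-7-en-1-ylmagnesium bromide 11 (not isolated)
Conditions: 10, Mg, I2 (cat.), THF, rt → 40 °C; then slow addition (1.15 equiv) to 9, THF, −78 °C; pH 7 buffer at −78 °C
Reagents that add atoms: none
Why: Grignard addition to the lactone carbonyl at −78 °C should stop at the magnesium hemiketal, which is kept until the cold quench; the product rests as the cyclic 5-hydroxyisoxazolidine form of the β-(hydroxyamino) ketone, C3 is an anomeric mixture that step 6 erases, and C3a stays cis because only that isomer can close.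

Step 6
Reactants: 12 (3aS,6aR)-1-(dodec-11-en-1-yl)-3-(oct-7-en-1-yl)hexahydro-1H-cyclopenta[c]isoxazol-3-ol
Product: 13 (3S,3aS,6aR)-1-(dodec-11-en-1-yl)-3-(oct-7-en-1-yl)hexahydro-1H-cyclopenta[c]isoxazole
Conditions: Et3SiH (4 equiv), BF3·OEt2 (2.5 equiv), CH2Cl2, −78 → −20 °C
Reagents that add atoms: none
Why: Ionic reduction of a lactol: loss of the exocyclic hydroxyl gives the ring-oxygen-stabilised C3 oxocarbenium ion of the cis-fused bicycle, and hydride from the silane enters on the convex face, anti to C4, so H3 ends cis to H3a and the octenyl chain on the concave face (3S); monosubstituted alkenes and the N–O bond are not touched under these conditions.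

Step 7
Reactants: 13 (3S,3aS,6aR)-1-(dodec-11-en-1-yl)-3-(oct-7-en-1-yl)hexahydro-1H-cyclopenta[c]isoxazole; 14 3-bromopyridine
Product: 16 3-[12-[(3S,3aS,6aR)-3-[8-(pyridin-3-yl)octyl]hexahydro-1H-cyclopenta[c]isoxazol-1-yl]dodecyl]pyridine (CNP0267546.1), via bis(B-alkyl-9-BBN) adduct 15 (not isolated)
Conditions: 9-BBN (3 equiv), THF, 0 °C → rt; then 14 (3 equiv), PdCl2(dppf)·CH2Cl2 (8 mol%), 3 M aq K3PO4, DMF, 60 °C
Reagents that add atoms: 3-bromopyridine (second molecule of 14), Brc1cccnc1
Why: Anti-Markovnikov hydroboration of both terminal alkenes with 9-BBN followed by a twofold B-alkyl Suzuki–Miyaura coupling, in which each of the two alkyl–boron ends takes up one molecule of 14 (two molecules in all); no stereocentre is involved, and the N–O bond should tolerate 9-BBN at rt and Pd(0).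

Compound list
1 | cyclopent-1-ene-1-carboxylic acid | O=C(O)C1=CCCC1 | starting material
2 | cyclopent-1-ene-1-carbonyl chloride (not isolated) | O=C(Cl)C1=CCCC1 | intermediate
3 | 1-(cyclopent-1-en-1-ylcarbonyl)-3,5-dimethyl-1H-pyrazole | O=C(C1=CCCC1)n1nc(C)cc1C | intermediate
4 | 12-bromododec-1-ene | C=CCCCCCCCCCCBr | starting material
5 | tert-butyl N-[(tert-butoxycarbonyl)oxy]carbamate | CC(C)(C)OC(=O)NOC(=O)OC(C)(C)C | starting material
6 | tert-butyl N-[(tert-butoxycarbonyl)oxy]-N-(dodec-11-en-1-yl)carbamate | C=CCCCCCCCCCCN(OC(=O)OC(C)(C)C)C(=O)OC(C)(C)C | intermediate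
7 | N-(dodec-11-en-1-yl)hydroxylamine | C=CCCCCCCCCCCNO | intermediate
8 | 1-{[(2R)-2-[dodec-11-en-1-yl(hydroxy)amino]cyclopentyl]carbonyl}-3,5-dimethyl-1H-pyrazole (C1 epimers, the cis (1S,2R) one closes; not isolated) | C=CCCCCCCCCCCN(O)[C@@H]1CCCC1C(=O)n1nc(C)cc1C | intermediate
9 | (3aS,6aR)-1-(dodec-11-en-1-yl)hexahydro-3H-cyclopenta[c]isoxazol-3-one | C=CCCCCCCCCCCN1OC(=O)[C@H]2CCC[C@H]21 | intermediate
10 | 8-bromooct-1-ene | C=CCCCCCCBr | starting material
11 | oct-7-en-1-ylmagnesium bromide (not isolated) | C=CCCCCCC[Mg]Br | intermediate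
12 | (3aS,6aR)-1-(dodec-11-en-1-yl)-3-(oct-7-en-1-yl)hexahydro-1H-cyclopenta[c]isoxazol-3-ol (C3 anomers) | C=CCCCCCCCCCCN1OC(O)(CCCCCCC=C)[C@H]2CCC[C@H]21 | intermediate
13 | (3S,3aS,6aR)-1-(dodec-11-en-1-yl)-3-(oct-7-en-1-yl)hexahydro-1H-cyclopenta[c]isoxazole | C=CCCCCCCCCCCN1O[C@@H](CCCCCCC=C)[C@H]2CCC[C@H]21 | intermediate
14 | 3-bromopyridine | Brc1cccnc1 | starting material
15 | (3S,3aS,6aR)-1-[12-(9-borabicyclo[3.3.1]nonan-9-yl)dodecyl]-3-[8-(9-borabicyclo[3.3.1]nonan-9-yl)octyl]hexahydro-1H-cyclopenta[c]isoxazole (not isolated) | B1(CCCCCCCCCCCCN2O[C@@H](CCCCCCCCB3C4CCCC3CCC4)[C@H]3CCC[C@H]32)C2CCCC1CCC2 | intermediate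
16 | 3-[12-[(3S,3aS,6aR)-3-[8-(pyridin-3-yl)octyl]hexahydro-1H-cyclopenta[c]isoxazol-1-yl]dodecyl]pyridine (CNP0267546.1) | c1cncc(CCCCCCCCCCCCN2O[C@@H](CCCCCCCCc3cccnc3)[C@H]3CCC[C@H]32)c1 | target

Total step count: 7. Longest linear sequence: 6 steps (steps 2–7, from 12-bromododec-1-ene).

Steps most likely to fail

Step 4. The α-branch is forced against the 5-methyl group of the pyrazole, so the enoyl unit may twist out of the chelate plane and add slowly or with poor facial discrimination. Direct acylation of the hydroxylamine at the carbonyl may compete. Equilibration of C3a in the adduct may be too slow, so that a trans adduct accumulates without lactonising. The fallback takes C3a and C6a from the chiral pool and sets out from bromide 4. N-Alkylation of methyl (1S,2R)-2-aminocyclopentane-1-carboxylate F1 (commercial as the hydrochloride, used in excess; K2CO3, NaI, MeCN, 60 °C) should give methyl (1S,2R)-2-(dodec-11-en-1-ylamino)cyclopentane-1-carboxylate F2. Oxidation of the secondary amine with dibenzoyl peroxide and K2HPO4 in DMF should give methyl (1S,2R)-2-[(benzoyloxy)(dodec-11-en-1-yl)amino]cyclopentane-1-carboxylate F3. Methanolysis of the benzoate (NaOMe cat., MeOH, 0 °C) should release methyl (1S,2R)-2-[(dodec-11-en-1-yl)(hydroxy)amino]cyclopentane-1-carboxylate F4, whose N–OH oxygen closes onto the ester on warming. The route is rejoined at lactone 9.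

Step 5. The magnesium hemiketal may collapse with expulsion of the N–O oxygen before the quench, freeing the ketone for a second addition, or the reagent may attack at nitrogen with N–O cleavage. The fallback sets out from lactone 9 and uses an acyclic acyl donor that cannot over-add. Ring-opening aminolysis with MeNH(OMe)·HCl and i-PrMgCl (THF, −20 °C) should give the Weinreb amide (1S,2R)-2-[(dodec-11-en-1-yl)(hydroxy)amino]-N-methoxy-N-methylcyclopentane-1-carboxamide F5. Reagent 11 (2.5 equiv, one consumed by N–OH; THF, 0 °C) should then add once through the chelated adduct. The quench releases 1-[(1S,2R)-2-[(dodec-11-en-1-yl)(hydroxy)amino]cyclopentyl]non-8-en-1-one F6, which closes to the hemiketal. The route is rejoined at 12.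

Step 7. The twofold coupling may stall after one arm, with protodeboronation or inhibition of palladium by the pyridine product and the ring nitrogen. The fallback inverts the polarity of the coupling and sets out from diene 13 through borane 15. Oxidation with NaBO3·4H2O should give 12-[(3S,3aS,6aR)-3-(8-hydroxyoctyl)hexahydro-1H-cyclopenta[c]isoxazol-1-yl]dodecan-1-ol F7. Appel iodination (I2, PPh3, imidazole, CH2Cl2) should give (3S,3aS,6aR)-1-(12-iodododecyl)-3-(8-iodooctyl)hexahydro-1H-cyclopenta[c]isoxazole F8. Copper-catalysed C(sp3)–C(sp2) coupling at both iodide ends (Li2CuCl4 cat., THF, −20 → 0 °C) with pyridin-3-ylmagnesium chloride F9, made from 14 by Br/Mg exchange with i-PrMgCl·LiCl and used in excess, should give the product. The route is rejoined at target 16.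

Further compounds
F1 | step 4 | methyl (1S,2R)-2-aminocyclopentane-1-carboxylate | COC(=O)[C@H]1CCC[C@H]1N
F2 | step 4 | methyl (1S,2R)-2-(dodec-11-en-1-ylamino)cyclopentane-1-carboxylate | COC(=O)[C@H]1CCC[C@H]1NCCCCCCCCCCC=C
F3 | step 4 | methyl (1S,2R)-2-[(benzoyloxy)(dodec-11-en-1-yl)amino]cyclopentane-1-carboxylate | COC(=O)[C@H]1CCC[C@H]1N(OC(=O)c1ccccc1)CCCCCCCCCCC=C
F4 | step 4 | methyl (1S,2R)-2-[(dodec-11-en-1-yl)(hydroxy)amino]cyclopentane-1-carboxylate | COC(=O)[C@H]1CCC[C@H]1N(O)CCCCCCCCCCC=C
F5 | step 5 | (1S,2R)-2-[(dodec-11-en-1-yl)(hydroxy)amino]-N-methoxy-N-methylcyclopentane-1-carboxamide | CON(C)C(=O)[C@H]1CCC[C@H]1N(O)CCCCCCCCCCC=C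
F6 | step 5 | 1-[(1S,2R)-2-[(dodec-11-en-1-yl)(hydroxy)amino]cyclopentyl]non-8-en-1-one | C=CCCCCCCC(=O)[C@H]1CCC[C@H]1N(O)CCCCCCCCCCC=C
F7 | step 7 | 12-[(3S,3aS,6aR)-3-(8-hydroxyoctyl)hexahydro-1H-cyclopenta[c]isoxazol-1-yl]dodecan-1-ol | OCCCCCCCCCCCCN1O[C@@H](CCCCCCCCO)[C@H]2CCC[C@H]21
F8 | step 7 | (3S,3aS,6aR)-1-(12-iodododecyl)-3-(8-iodooctyl)hexahydro-1H-cyclopenta[c]isoxazole | ICCCCCCCCCCCCN1O[C@@H](CCCCCCCCI)[C@H]2CCC[C@H]21
F9 | step 7 | pyridin-3-ylmagnesium chloride | Cl[Mg]c1cccnc1
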